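## Structural features

The target, C29H38O8, is a depside in which two benzene rings are joined only through one aryl ester; it has no other ring and no stereocentre, so no stereocentres stand next to each other. Ring A is the acyl half: its C1 carries the ester carbonyl, C2 and C4 carry methoxy groups and C6 carries a 2-oxoheptyl chain. Ring B is the phenol half: its C4 oxygen is the ester oxygen, C1 carries a free carboxyl, C2 a methoxy group and C6 a pentyl chain. Both ring-bound carbonyl carbons sit between two ortho substituents and are therefore hindered. The fragile groups are the aryl ester, which gives up its phenoxide easily to base, nucleophiles or electrons, and the benzylic ketone, whose enol oxygen can close a six-membered lactone onto the ring A acyl carbon and expel ring B, a closure that threatens every ring A intermediate holding the free ketone beside an acid or an activated acyl group. The real difficulty is to end with a free, hindered carboxyl on ring B while the only other acyl group is a cleavable ester and the ketone stays masked. The key step exploits C1 of ring B: flanked by the C2 methoxy and the C6 pentyl group, it can carry bromine through the whole assembly and take up CO2 at the end, so no carboxyl protecting group has to be told apart from the depside link.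

## Logic of the disconnections

17 to 16. No skeletal bond is cut; the C2 carbonyl of the heptyl chain of 17 is returned to the dioxolane of 16. While this carbon is a ketal, no intermediate can enol-lactonise onto the ring A acyl group or be deprotonated at the benzylic CH2. The gain is that base, acyl activation and a cathode can all be used earlier. The forward step must open the ketal without touching the aryl ester.

16 to 14 and 15. The bond between C1 of ring B and the carboxyl carbon is cut. This removes any need for a carboxyl protecting group beside the depside ester, and 14 is a neutral, robust aryl bromide. The forward step must activate a C–Br bond with two ortho neighbours and leave the aryl ester alone.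

14 to 13 and 7. The acyl C–O bond of the depside is cut, dividing the molecule into two rings of similar size. The forward step must acylate a phenol with a 2,6-disubstituted benzoic acid in a medium that is not acidic, because the dioxolane is present.

7 to 5 (through 6). The phenolic C–O bond of 7 is traced back to the one ring C–H of 5 that has no ortho substituent. This takes the oxygen out of the ring B precursor and leaves a simple 1,2,3-trisubstituted arene. The forward step must be sterically controlled and must tolerate the C–Br bond.

5 to 4, and 4 to 1 and 2 (through 3). The pentyl chain is cut between its benzylic carbon and the next carbon, as a C=C bond in 4, which leads to 1 and 2. The alkene must then be saturated without hydrogenolysis of the C–Br bond.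

13 to 12, and 12 to 11. Two functional-group changes, no skeletal bond: the acid comes from its methyl ester and the dioxolane from the ketone. The order matters: the ketal is put on while the carboxyl is still a methyl ester, because a free keto acid or its activated form would close to the six-membered enol lactone. The forward steps must ketalise under mild conditions and then saponify a hindered ester, which is safe because nothing else in 12 is base-sensitive.

11 to 8 and 9 (through 10). The bond between the benzylic CH2 of ring A and the ketone carbon is cut, which gives two simple pieces. The forward step must acylate the benzylic anion once only and must keep a ketone enolate from meeting the ortho ester.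

## Other disconnections considered

Alternative 1: Ring B would be cut across its C1–C2 and C5–C6 bonds, which leads back to benzyl oct-2-ynoate A2 and 1,1-dimethoxy-3-(trimethylsilyloxy)buta-1,3-diene A3.
In the forward key step a thermal Diels–Alder addition would join the CH2 terminus of A3 to the pentyl-bearing alkyne carbon of A2 and the ketene-acetal carbon to the ester-bearing one. Loss of one methoxy group and of the silyl group would aromatise the adduct to benzyl 4-hydroxy-2-methoxy-6-pentylbenzoate A1. A1 would then be acylated by 13, freed of its benzyl group by hydrogenolysis to reach 16, and deketalised as in step 9.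
In its favour, the polarity of the two partners fixes the positions of all three oxygens, the carboxyl carbon is present from the start, and it is released by neutral hydrogenolysis with no halogen and no electrochemistry.
Against it, a β-alkyl ynoate such as A2 should be a sluggish dienophile that needs long heating, A3 is a moisture-sensitive ketene acetal that may not survive such heating, and the benzyl ester costs a deprotection.
In comparison, on the mechanism of the end game this alternative is the better one, because the ring B carboxyl is never in doubt, whereas step 8 is untested on this substitution pattern. On structure the two are equal, since both fix the ring B pattern unambiguously. On step economy they are about equal (nine steps against nine or ten).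

Alternative 2: The depside C–O bond and the C1–C6 bond of ring A would both be cut, so that ring A comes from an open polyketide chain and ring B from the phenol A1.
In the forward key step, heating 2,2-dimethyl-6-[2,4-dioxo-5-(2-pentyl-1,3-dioxolan-2-yl)pentyl]-4H-1,3-dioxin-4-one A5 should release the acylketene 3,5,7-trioxo-8-(2-pentyl-1,3-dioxolan-2-yl)oct-1-en-1-one A6 by retro-[4+2] fragmentation. A1 would trap A6 as the triketo ester benzyl 2-methoxy-6-pentyl-4-{[3,5,7-trioxo-8-(2-pentyl-1,3-dioxolan-2-yl)octanoyl]oxy}benzoate A7. Aldol condensation of chain C2 onto the C7 ketone, followed by dehydration, would give benzyl 4-({2,4-dihydroxy-6-[(2-pentyl-1,3-dioxolan-2-yl)methyl]benzoyl}oxy)-2-methoxy-6-pentylbenzoate A4.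
In its favour, the hindered ester bond forms under neutral thermal conditions with no activation of a 2,6-disubstituted acid, which is better than step 7 of the chosen plan, and the plan is convergent and biomimetic.
Against it, A4 has two free phenols, one of them chelated to the ester carbonyl, and both must be methylated with base in the presence of the depside link. A5 needs several steps and carries a ketal β to a ketone that may open by elimination. A7 can cyclise in other modes, including ones that expel the ring B phenoxide. Ring B still has to be made as A1 and freed by hydrogenolysis.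
In comparison, the alternative is better on mechanism at ester formation but weaker on structure, because the methylation pattern must be repaired late. On step economy it is clearly longer than the chosen plan.

Alternative 3: Ring A would be cut across its C1–C2 and C5–C6 bonds, the ester bond already being in place.
In the forward key step the aryl ynoate benzyl 2-methoxy-6-pentyl-4-{[4-(2-pentyl-1,3-dioxolan-2-yl)but-2-ynoyl]oxy}benzoate A9 would be made from A1 and 4-(2-pentyl-1,3-dioxolan-2-yl)but-2-ynoic acid A10. Diels–Alder addition of A3 to A9, loss of one methoxy group and desilylation would give benzyl 4-({4-hydroxy-2-methoxy-6-[(2-pentyl-1,3-dioxolan-2-yl)methyl]benzoyl}oxy)-2-methoxy-6-pentylbenzoate A8. A8 would still need O-methylation and hydrogenolysis to reach 16.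
In its favour, the ester is made from an unhindered acid, which is better than step 7, an aryl ynoate should be a more reactive dienophile than A2, only one unchelated phenol has to be methylated, and the cycloaddition places the C2 methoxy and the C6 side chain.
Against it, A10 needs its own synthesis, and its CH2 group between the alkyne and the ketal may isomerise to an allene on heating or with base. A9 may suffer conjugate addition or acyl transfer from the nucleophilic diene. A1 is still required.
In comparison, on ester formation the alternative is better. On structure it is about equal, since ring A ends one methylation short. On mechanism and step economy the chosen plan is ahead, because it uses no thermally demanding cycloaddition on a fragile substrate and is several steps shorter.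

Key step: step 8

Assumption: 8 and 9 are taken to be catalogue chemicals; 4 is drawn as the Z alkene that a non-stabilised ylide should favour, and any E isomer is carried on because both give 5.

## Steps

Step 1
Reactants: 1 2-bromo-3-methoxybenzaldehyde; 2 butyltriphenylphosphonium bromide
Product: 4 2-bromo-1-methoxy-3-[(1Z)-pent-1-en-1-yl]benzene, via butylidenetriphenylphosphorane 3 (not isolated)
Conditions: KOt-Bu, THF, 0 °C → rt
Reagents that add atoms: none
Why: Wittig olefination of a non-enolisable aldehyde with a non-stabilised ylide is reliable and should favour the Z alkene. The geometry is of no consequence because step 2 removes the double bond, and the aryl bromide is inert to the ylide.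

Step 2
Reactants: 4 2-bromo-1-methoxy-3-[(1Z)-pent-1-en-1-yl]benzene
Product: 5 2-bromo-1-methoxy-3-pentylbenzene
Conditions: TsNHNH2, NaOAc, DME/H2O, reflux
Reagents that add atoms: none
Why: Diimide reduction transfers two hydrogens to the C=C bond in a concerted syn fashion and, unlike hydrogenation over palladium, cannot hydrogenolyse the C–Br bond that the key step needs.

Step 3
Reactants: 5 2-bromo-1-methoxy-3-pentylbenzene
Product: 7 4-bromo-3-methoxy-5-pentylphenol, via aryl pinacolboronate 6 (not isolated)
Conditions: [Ir(OMe)(cod)]2 (cat.), 4,4'-di-tert-butyl-2,2'-bipyridine (cat.), B2pin2, THF, 80 °C; then KHSO5 (as 2KHSO5·KHSO4·K2SO4), acetone/H2O, 0 °C → rt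
Reagents that add atoms: potassium peroxymonosulfate, [K+].[O-]S(=O)(=O)OO (gives the phenol oxygen of 7); bis(pinacolato)diboron, CC1(C)OB(B2OC(C)(C)C(C)(C)O2)OC1(C)C (gives the boryl group of 6, lost again on oxidation)
Why: Iridium-catalysed C–H borylation is governed by sterics and should select C5, the only ring hydrogen without an ortho substituent, while leaving the C–Br bond alone. Oxidation of the crude boronate with peroxymonosulfate converts C–B into C–OH at the same position.

Step 4
Reactants: 8 methyl 2,4-dimethoxy-6-methylbenzoate; 9 N-methoxy-N-methylhexanamide
Product: 11 methyl 2,4-dimethoxy-6-(2-oxoheptyl)benzoate, via lithiated toluate 10 (not isolated)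
Conditions: LiN(i-Pr)2, THF, −78 °C; then 9, −78 → −40 °C; aq. NH4Cl
Reagents that add atoms: none
Why: Lateral (benzylic) lithiation of an ortho-toluate gives an anion that is acylated at carbon. In this Weinreb ketone synthesis the chelated tetrahedral adduct survives until the quench, which prevents over-addition and keeps a ketone enolate from facing the ortho ester.

Step 5
Reactants: 11 methyl 2,4-dimethoxy-6-(2-oxoheptyl)benzoate
Product: 12 methyl 2,4-dimethoxy-6-[(2-pentyl-1,3-dioxolan-2-yl)methyl]benzoate
Conditions: TMSOCH2CH2OTMS, TMSOTf (cat.), CH2Cl2, −78 → −20 °C; pyridine quench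
Reagents that add atoms: 1,2-bis(trimethylsilyloxy)ethane, C[Si](C)(C)OCCO[Si](C)(C)C
Why: Noyori ketalisation (silyl transfer under catalytic TMSOTf) is aprotic and runs cold, so the dioxolane should form faster than any acid-promoted closure of the keto ester to an enol lactone. Doing this at the methyl ester stage avoids the free keto acid, which would cyclise.

Step 6
Reactants: 12 methyl 2,4-dimethoxy-6-[(2-pentyl-1,3-dioxolan-2-yl)methyl]benzoate
Product: 13 2,4-dimethoxy-6-[(2-pentyl-1,3-dioxolan-2-yl)methyl]benzoic acid
Conditions: KOH, DMSO/H2O, 90 °C; then aq. KHSO4, 0 °C, to pH 4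
Reagents that add atoms: potassium hydroxide, [K+].[OH-] (one carboxyl oxygen)
Why: Saponification of a 2,6-disubstituted benzoate is slow, but aryl ethers and the dioxolane are inert to hydroxide, so forcing conditions can be used. Cold, mild acidification and prompt use keep the dioxolane intact.

Step 7
Reactants: 13 2,4-dimethoxy-6-[(2-pentyl-1,3-dioxolan-2-yl)methyl]benzoic acid; 7 4-bromo-3-methoxy-5-pentylphenol
Product: 14 4-bromo-3-methoxy-5-pentylphenyl 2,4-dimethoxy-6-[(2-pentyl-1,3-dioxolan-2-yl)methyl]benzoate
Conditions: DCC, DMAP, CH2Cl2, 0 °C → rt
Reagents that add atoms: none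
Why: Steglich esterification: DMAP converts the O-acylisourea into an acylpyridinium ion that the unhindered phenol 7 attacks. The medium is not acidic, so the dioxolane survives, and the aryl bromide is a spectator.

Step 8
Reactants: 14 4-bromo-3-methoxy-5-pentylphenyl 2,4-dimethoxy-6-[(2-pentyl-1,3-dioxolan-2-yl)methyl]benzoate; 15 carbon dioxide
Product: 16 4-({2,4-dimethoxy-6-[(2-pentyl-1,3-dioxolan-2-yl)methyl]benzoyl}oxy)-2-methoxy-6-pentylbenzoic acid
Conditions: NiBr2(2,2'-bipyridine) (10 mol%), 2,2'-bipyridine (10 mol%), Bu4NBF4, CO2 (1 atm), dry DMF, Mg anode, carbon-felt cathode, undivided cell, constant current, 20 °C; then aq. KHSO4, 0 °C, to pH 4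
Reagents that add atoms: none
Why: At the cathode NiBr2(2,2'-bipyridine) is reduced to a bipyridine complex of zerovalent nickel, which adds oxidatively to the C1–Br bond of ring B; one more electron turns the aryl bromide complex of divalent nickel into an aryl complex of monovalent nickel, CO2 inserts into its Ni–C bond, and a final electron returns zerovalent nickel while magnesium cations from the dissolving anode pair with the carboxylate. The closest known reaction type is the nickel–bipyridine catalysed electroreductive carboxylation of aryl bromides with CO2 at a sacrificial magnesium anode, applied here to a bromide with two ortho substituents and a remote aryl ester. One C–C bond is formed, no ring is closed and no stereocentre arises. Chemoselectivity for C–Br over the aryl ester is needed: the mediator holds the working potential near that of the nickel complex, well positive of the reduction of an aryl benzoate, and insertion of the bipyridine complex of zerovalent nickel into an ester C–O bond is not expected at 20 °C. Carboxylation must also outrun hydrodebromination, and the dry, CO2-saturated medium together with the absence of acidic C–H bonds leaves the aryl nickel intermediate no proton source. The dioxolane prevents electrogenerated base from forming an enolate, which would otherwise be carboxylated at the benzylic carbon or close a lactone with loss of ring B. The ortho methoxy and pentyl groups should slow oxidative addition and insertion but also suppress biaryl homocoupling, and the magnesium carboxylate is too weak a nucleophile to attack the depside ester.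

Step 9
Reactants: 16 4-({2,4-dimethoxy-6-[(2-pentyl-1,3-dioxolan-2-yl)methyl]benzoyl}oxy)-2-methoxy-6-pentylbenzoic acid
Product: 17 4-{[2,4-dimethoxy-6-(2-oxoheptyl)benzoyl]oxy}-2-methoxy-6-pentylbenzoic acid
Conditions: PPTS (cat.), acetone/H2O (9:1), 45 °C
Reagents that add atoms: water, O
Why: Mildly acidic hydrolysis of the dioxolane should release the dialkyl ketone well before the hindered aryl ester is hydrolysed or attacked by the ketone enol. No other group is affected and there is no stereocentre to consider.

## Compound list

1 | 2-bromo-3-methoxybenzaldehyde | COc1cccc(C=O)c1Br | starting material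
2 | butyltriphenylphosphonium bromide | CCCC[P+](c1ccccc1)(c1ccccc1)c1ccccc1.[Br-] | starting material
3 | butylidenetriphenylphosphorane | CCCC=P(c1ccccc1)(c1ccccc1)c1ccccc1 | intermediate
4 | 2-bromo-1-methoxy-3-[(1Z)-pent-1-en-1-yl]benzene | CCC/C=C\c1cccc(OC)c1Br | intermediate
5 | 2-bromo-1-methoxy-3-pentylbenzene | CCCCCc1cccc(OC)c1Br | intermediate
6 | 2-(4-bromo-3-methoxy-5-pentylphenyl)-4,4,5,5-tetramethyl-1,3,2-dioxaborolane | CCCCCc1cc(B2OC(C)(C)C(C)(C)O2)cc(OC)c1Br | intermediate
7 | 4-bromo-3-methoxy-5-pentylphenol | CCCCCc1cc(O)cc(OC)c1Br | intermediate
8 | methyl 2,4-dimethoxy-6-methylbenzoate | COC(=O)c1c(C)cc(OC)cc1OC | starting material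
9 | N-methoxy-N-methylhexanamide | CCCCCC(=O)N(C)OC | starting material
10 | [3,5-dimethoxy-2-(methoxycarbonyl)phenyl]methyllithium | [Li]Cc1cc(OC)cc(OC)c1C(=O)OC | intermediate
11 | methyl 2,4-dimethoxy-6-(2-oxoheptyl)benzoate | CCCCCC(=O)Cc1cc(OC)cc(OC)c1C(=O)OC | intermediate
12 | methyl 2,4-dimethoxy-6-[(2-pentyl-1,3-dioxolan-2-yl)methyl]benzoate | CCCCCC1(Cc2cc(OC)cc(OC)c2C(=O)OC)OCCO1 | intermediate
13 | 2,4-dimethoxy-6-[(2-pentyl-1,3-dioxolan-2-yl)methyl]benzoic acid | CCCCCC1(Cc2cc(OC)cc(OC)c2C(=O)O)OCCO1 | intermediate
14 | 4-bromo-3-methoxy-5-pentylphenyl 2,4-dimethoxy-6-[(2-pentyl-1,3-dioxolan-2-yl)methyl]benzoate | CCCCCC1(Cc2cc(OC)cc(OC)c2C(=O)Oc2cc(CCCCC)c(Br)c(OC)c2)OCCO1 | intermediate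
15 | carbon dioxide | O=C=O | starting material
16 | 4-({2,4-dimethoxy-6-[(2-pentyl-1,3-dioxolan-2-yl)methyl]benzoyl}oxy)-2-methoxy-6-pentylbenzoic acid | CCCCCC1(Cc2cc(OC)cc(OC)c2C(=O)Oc2cc(CCCCC)c(C(=O)O)c(OC)c2)OCCO1 | intermediate
17 | 4-{[2,4-dimethoxy-6-(2-oxoheptyl)benzoyl]oxy}-2-methoxy-6-pentylbenzoic acid | CCCCCC(=O)Cc1cc(OC)cc(OC)c1C(=O)Oc1cc(CCCCC)c(C(=O)O)c(OC)c1 | target

## Step count and least certain steps

Total steps: 9. Longest linear sequence: 6 (steps 1, 2, 3, 7, 8, 9; the ring A branch, steps 4, 5, 6, 7, 8, 9, is equally long).

Step 8 (key step). Oxidative addition at a C–Br bond with two ortho neighbours may be slow. The aryl nickel intermediate could then be diverted to hydrodebromination by traces of water or by hydrogen abstraction from the solvent. If the catalyst is starved, the cathode potential could drift negative and begin reductive cleavage of the aryl ester. The fallback sets out from 14 and replaces reductive carboxylation by palladium-catalysed alkoxycarbonylation: Pd(OAc)2, Xantphos, CO (1 atm), benzyl alcohol and Et3N in toluene at 90 °C should give benzyl 4-({2,4-dimethoxy-6-[(2-pentyl-1,3-dioxolan-2-yl)methyl]benzoyl}oxy)-2-methoxy-6-pentylbenzoate F1. Hydrogenolysis of F1 with H2 over Pd/C in EtOAc at rt touches neither the aryl ester nor the dioxolane and comes back to the route at 16, at the cost of one step.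

Step 7. Acyl transfer from the hindered activated acid to the phenol may be slower than rearrangement of the O-acylisourea to an unreactive N-acylurea. A dioxolane oxygen may also take part at the activated acyl carbon. The fallback sets out from 13 and uses a preformed acyl fluoride: cyanuric fluoride and pyridine in CH2Cl2 at −10 °C should give 2,4-dimethoxy-6-[(2-pentyl-1,3-dioxolan-2-yl)methyl]benzoyl fluoride F2. F2 is small, isolable and little inclined to ionise. Treated with 7, i-Pr2NEt and catalytic DMAP in MeCN, it comes back to the route at 14.

Step 5. Lewis-acid activation of the ketone may let the ortho ester carbonyl take part, so closure to the enol lactone with loss of the methyl group could compete with ketalisation. The hindered saponification of step 6 is the next weak point on the same branch. The fallback sets out from 9, puts the ketal on before the ring carries any acyl group, and bypasses steps 4 to 6. Addition of (3,5-dimethoxybenzyl)magnesium chloride F3, made from 3,5-dimethoxybenzyl chloride and Mg in THF, to 9 should give 1-(3,5-dimethoxyphenyl)heptan-2-one F4. Ethylene glycol and catalytic TsOH in toluene with azeotropic removal of water should then give 2-[(3,5-dimethoxyphenyl)methyl]-2-pentyl-1,3-dioxolane F5; nothing on the ring can cyclise. NBS in MeCN at 0 °C over NaHCO3 should brominate mainly ortho to the side chain and para to a methoxy group, giving 2-[(2-bromo-3,5-dimethoxyphenyl)methyl]-2-pentyl-1,3-dioxolane F6. Bromine–lithium exchange with n-BuLi in THF at −78 °C gives {2,4-dimethoxy-6-[(2-pentyl-1,3-dioxolan-2-yl)methyl]phenyl}lithium F7, which is quenched with CO2; cold work-up with aq. KHSO4 comes back to the route at 13.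

Step 9. Once the ketone is free, acid-promoted enolisation could lead to lactonisation onto the aryl ester with expulsion of the ring B phenol, while too gentle a treatment could leave the hydrolysis incomplete. The fallback sets out from 16 and replaces Brønsted-acid hydrolysis by non-hydrolytic exchange of the dioxolane onto the solvent: catalytic I2 in dry acetone at rt, with no water and no protic acid, and comes back to the route at 17. This fallback makes no new compound and is entered as F0.

## Further compounds

F1 | step 8 | benzyl 4-({2,4-dimethoxy-6-[(2-pentyl-1,3-dioxolan-2-yl)methyl]benzoyl}oxy)-2-methoxy-6-pentylbenzoate | CCCCCC1(Cc2cc(OC)cc(OC)c2C(=O)Oc2cc(CCCCC)c(C(=O)OCc3ccccc3)c(OC)c2)OCCO1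
F2 | step 7 | 2,4-dimethoxy-6-[(2-pentyl-1,3-dioxolan-2-yl)methyl]benzoyl fluoride | CCCCCC1(Cc2cc(OC)cc(OC)c2C(F)=O)OCCO1
F3 | step 5 | (3,5-dimethoxybenzyl)magnesium chloride | COc1cc(C[Mg]Cl)cc(OC)c1
F4 | step 5 | 1-(3,5-dimethoxyphenyl)heptan-2-one | CCCCCC(=O)Cc1cc(OC)cc(OC)c1
F5 | step 5 | 2-[(3,5-dimethoxyphenyl)methyl]-2-pentyl-1,3-dioxolane | CCCCCC1(Cc2cc(OC)cc(OC)c2)OCCO1
F6 | step 5 | 2-[(2-bromo-3,5-dimethoxyphenyl)methyl]-2-pentyl-1,3-dioxolane | CCCCCC1(Cc2cc(OC)cc(OC)c2Br)OCCO1
F7 | step 5 | {2,4-dimethoxy-6-[(2-pentyl-1,3-dioxolan-2-yl)methyl]phenyl}lithium | [Li]c1c(OC)cc(OC)cc1CC1(CCCCC)OCCO1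
F0 | step 9 | none | none
A1 | alternative 1 | benzyl 4-hydroxy-2-methoxy-6-pentylbenzoate | CCCCCc1cc(O)cc(OC)c1C(=O)OCc1ccccc1
A2 | alternative 1 | benzyl oct-2-ynoate | CCCCCC#CC(=O)OCc1ccccc1
A3 | alternative 1 | 1,1-dimethoxy-3-(trimethylsilyloxy)buta-1,3-diene | COC(OC)=CC(=C)O[Si](C)(C)C
A4 | alternative 2 | benzyl 4-({2,4-dihydroxy-6-[(2-pentyl-1,3-dioxolan-2-yl)methyl]benzoyl}oxy)-2-methoxy-6-pentylbenzoate | CCCCCC1(Cc2cc(O)cc(O)c2C(=O)Oc2cc(CCCCC)c(C(=O)OCc3ccccc3)c(OC)c2)OCCO1
A5 | alternative 2 | 2,2-dimethyl-6-[2,4-dioxo-5-(2-pentyl-1,3-dioxolan-2-yl)pentyl]-4H-1,3-dioxin-4-one | CCCCCC1(CC(=O)CC(=O)CC2=CC(=O)OC(C)(C)O2)OCCO1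
A6 | alternative 2 | 3,5,7-trioxo-8-(2-pentyl-1,3-dioxolan-2-yl)oct-1-en-1-one | CCCCCC1(CC(=O)CC(=O)CC(=O)C=C=O)OCCO1
A7 | alternative 2 | benzyl 2-methoxy-6-pentyl-4-{[3,5,7-trioxo-8-(2-pentyl-1,3-dioxolan-2-yl)octanoyl]oxy}benzoate | CCCCCC1(CC(=O)CC(=O)CC(=O)CC(=O)Oc2cc(CCCCC)c(C(=O)OCc3ccccc3)c(OC)c2)OCCO1
A8 | alternative 3 | benzyl 4-({4-hydroxy-2-methoxy-6-[(2-pentyl-1,3-dioxolan-2-yl)methyl]benzoyl}oxy)-2-methoxy-6-pentylbenzoate | CCCCCC1(Cc2cc(O)cc(OC)c2C(=O)Oc2cc(CCCCC)c(C(=O)OCc3ccccc3)c(OC)c2)OCCO1
A9 | alternative 3 | benzyl 2-methoxy-6-pentyl-4-{[4-(2-pentyl-1,3-dioxolan-2-yl)but-2-ynoyl]oxy}benzoate | CCCCCC1(CC#CC(=O)Oc2cc(CCCCC)c(C(=O)OCc3ccccc3)c(OC)c2)OCCO1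
A10 | alternative 3 | 4-(2-pentyl-1,3-dioxolan-2-yl)but-2-ynoic acid | CCCCCC1(CC#CC(=O)O)OCCO1
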